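**Retrosynthetic overview**
1. Target ⇐ acetyl-protected ferulic acid + silyl-protected hydroazulenol 14 (ester C–O bond, then one fluoride deprotection).
2. 14 ⇐ cis-decalin mesylate 13 by a stereospecific Wagner–Meerwein 1,2-shift: the mesylate-bearing six-membered ring contracts to the cyclopentane while the other expands to the cycloheptene, and E1 loss of H gives C1=C10.
3. 13 ⇐ Diels–Alder adduct 7 by methylenation/hydrogenation (C4), reagent-controlled reduction (C1–OH, also the resolution) and hydroboration (C7–H, C8–OH).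
4. 7 ⇐ 2-methylcyclohex-2-ene-1,4-dione 6 + 2-substituted butadiene 4, both one step from cheap feedstocks.
5. Ring order: cyclohexene ring by Diels–Alder onto the six-membered ring of 6; then the five- and seven-membered rings together in step 9.

Assumption: 7–9 are racemic and are named and drawn as the enantiomer that is carried on after step 6; β is the face of the angular methyl group, α the opposite face.

**Route**

Step 1
Reactants: 1 2-methylbut-3-yn-2-ol; 2 ethylene
Product: 4 triethyl[(2-methyl-3-methylidenepent-4-en-2-yl)oxy]silane, via dienol 3 (not isolated)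
Conditions: C2H4 (1 atm), second-generation Grubbs catalyst RuCl2(=CHPh)(PCy3)(H2IMes) 3 mol%, CH2Cl2, 40 °C; then Et3SiOTf, 2,6-lutidine, 0 °C
Reagents that add atoms: triethylsilyl trifluoromethanesulfonate, CC[Si](CC)(CC)OS(=O)(=O)C(F)(F)F
Why: Ethylene–alkyne cross enyne metathesis turns the terminal alkyne into the 2-substituted buta-1,3-diene, and the tertiary alcohol is silylated in the same pot so that it cannot later trap the C10 cation of step 9.

Step 2
Reactants: 5 3-methylcyclohex-2-en-1-one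
Product: 6 2-methylcyclohex-2-ene-1,4-dione
Conditions: Rh2(C6H10NO)4 (dirhodium tetracaprolactamate) 1 mol%, t-BuOOH, K2CO3, CH2Cl2, rt
Reagents that add atoms: tert-butyl hydroperoxide, CC(C)(C)OO
Why: Radical allylic (γ-CH2) oxidation of an enone to the ene-dione; the ring CH2 next to the alkene is the only secondary allylic position.

Step 3
Reactants: 4 triethyl[(2-methyl-3-methylidenepent-4-en-2-yl)oxy]silane; 6 2-methylcyclohex-2-ene-1,4-dione
Product: 7 rac-(4aR,8aS)-8a-methyl-6-{2-[(triethylsilyl)oxy]propan-2-yl}-4a,5,8,8a-tetrahydronaphthalene-1,4(2H,3H)-dione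
Conditions: toluene, 80 °C, sealed tube, no Lewis acid
Reagents that add atoms: none
Why: Thermal Diels–Alder reaction; suprafacial addition to the ring alkene gives the cis ring fusion (4aβ-H, 8aβ-CH3), and without a Lewis acid the more nucleophilic diene terminus (next to the substituted carbon) bonds to the unsubstituted, more electrophilic alkene carbon, placing the side chain on C6.

Step 4
Reactants: 7 rac-(4aR,8aS)-8a-methyl-6-{2-[(triethylsilyl)oxy]propan-2-yl}-4a,5,8,8a-tetrahydronaphthalene-1,4(2H,3H)-dione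
Product: 8 rac-(4aS,8aS)-8a-methyl-4-methylidene-6-{2-[(triethylsilyl)oxy]propan-2-yl}-3,4,4a,5,8,8a-hexahydronaphthalen-1(2H)-one
Conditions: Ti(C5H5)2(CH3)2 1.5 equiv, toluene, 65 °C
Reagents that add atoms: bis(cyclopentadienyl)dimethyltitanium, C[Ti](C)(C1C=CC=C1)C1C=CC=C1
Why: Petasis methylenation attacks the C4 ketone and spares the neopentyl C1 ketone beside the quaternary carbon, and being non-basic it leaves the epimerisable C4a centre cis.

Step 5
Reactants: 8 rac-(4aS,8aS)-8a-methyl-4-methylidene-6-{2-[(triethylsilyl)oxy]propan-2-yl}-3,4,4a,5,8,8a-hexahydronaphthalen-1(2H)-one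
Product: 9 rac-(4S,4aS,8aS)-4,8a-dimethyl-6-{2-[(triethylsilyl)oxy]propan-2-yl}-3,4,4a,5,8,8a-hexahydronaphthalen-1(2H)-one
Conditions: H2 (1 atm), RhCl(PPh3)3 5 mol%, benzene–EtOH, rt
Reagents that add atoms: none
Why: Homogeneous hydrogenation with Wilkinson's catalyst reduces only the 1,1-disubstituted exocyclic alkene and is expected to deliver H to C4 from the convex β face of the cis-decalin, giving 4α-CH3 with H4 cis to H4a; this facial preference is conformer-dependent and is an assumption, not a certainty.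

Step 6
Reactants: 9 rac-(4S,4aS,8aS)-4,8a-dimethyl-6-{2-[(triethylsilyl)oxy]propan-2-yl}-3,4,4a,5,8,8a-hexahydronaphthalen-1(2H)-one
Product: 10 (1S,4S,4aS,8aS)-4,8a-dimethyl-6-{2-[(triethylsilyl)oxy]propan-2-yl}-1,2,3,4,4a,5,8,8a-octahydronaphthalen-1-ol
Conditions: (R)-2-methyl-CBS-oxazaborolidine 20 mol%, BH3·SMe2, toluene, −20 °C; MeOH; silica separation of the diastereomeric alcohols
Reagents that add atoms: none
Why: Corey–Bakshi–Shibata reduction, in which the catalyst tells the quaternary C8a from the C2 methylene and gives the 1S carbinol from both enantiomers of 9; the needed enantiomer therefore gives the equatorial 1β-alcohol 10 and the other gives a 1α-diastereomer that is separated, so this step sets C1 and resolves the series.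

Step 7
Reactants: 10 (1S,4S,4aS,8aS)-4,8a-dimethyl-6-{2-[(triethylsilyl)oxy]propan-2-yl}-1,2,3,4,4a,5,8,8a-octahydronaphthalen-1-ol
Product: 11 (1S,4S,4aS,8aS)-4,8a-dimethyl-6-{2-[(triethylsilyl)oxy]propan-2-yl}-1,2,3,4,4a,5,8,8a-octahydronaphthalen-1-yl methanesulfonate
Conditions: MsCl, Et3N, CH2Cl2, 0 °C
Reagents that add atoms: methanesulfonyl chloride, CS(=O)(=O)Cl
Why: Sulfonylation through sulfene works on the hindered neopentyl alcohol with retention at C1, and the neopentyl mesylate is inert to SN2 and so survives step 8.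

Step 8
Reactants: 11 (1S,4S,4aS,8aS)-4,8a-dimethyl-6-{2-[(triethylsilyl)oxy]propan-2-yl}-1,2,3,4,4a,5,8,8a-octahydronaphthalen-1-yl methanesulfonate
Product: 13 (1S,4S,4aS,6S,7S,8aS)-7-hydroxy-4,8a-dimethyl-6-{2-[(triethylsilyl)oxy]propan-2-yl}decahydronaphthalen-1-yl methanesulfonate, via alkylborane 12 (not isolated)
Conditions: BH3·THF, THF, 0 °C to rt; then NaOH, H2O2, 0 °C
Reagents that add atoms: hydrogen peroxide, OO
Why: Hydroboration–oxidation of the trisubstituted alkene puts boron on the less substituted C7 and adds H and B syn from the convex β face, so 6β-H and 7β-OH are set together with the side chain α (trans to OH, H6 cis to H4a).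

Step 9
Reactants: 13 (1S,4S,4aS,6S,7S,8aS)-7-hydroxy-4,8a-dimethyl-6-{2-[(triethylsilyl)oxy]propan-2-yl}decahydronaphthalen-1-yl methanesulfonate
Product: 14 (3S,3aS,5S,6S)-3,8-dimethyl-5-{2-[(triethylsilyl)oxy]propan-2-yl}-1,2,3,3a,4,5,6,7-octahydroazulen-6-ol
Conditions: 2,6-lutidine, (CF3)2CHOH, 40 °C
Reagents that add atoms: none
Why: Solvolytic Wagner–Meerwein 1,2-alkyl shift (ring contraction with ring expansion): the equatorial 1β-mesylate is antiperiplanar to the C8a–C4a bond, C4a migrates with retention to C1 as mesylate leaves, and the tertiary C8a cation loses the C1 proton to give the tetrasubstituted alkene, while the four remaining stereocentres are untouched.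

Step 10
Reactants: 14 (3S,3aS,5S,6S)-3,8-dimethyl-5-{2-[(triethylsilyl)oxy]propan-2-yl}-1,2,3,3a,4,5,6,7-octahydroazulen-6-ol; 15 (2E)-3-[4-(acetyloxy)-3-methoxyphenyl]prop-2-enoic acid
Product: 16 (3S,3aS,5S,6S)-3,8-dimethyl-5-{2-[(triethylsilyl)oxy]propan-2-yl}-1,2,3,3a,4,5,6,7-octahydroazulen-6-yl (2E)-3-[4-(acetyloxy)-3-methoxyphenyl]prop-2-enoate
Conditions: EDC·HCl, DMAP, CH2Cl2, rt
Reagents that add atoms: none
Why: Steglich esterification acylates the only free hydroxyl with retention at C8; the phenol is masked as acetate so it cannot self-acylate and the E alkene is not touched.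

Step 11
Reactants: 16 (3S,3aS,5S,6S)-3,8-dimethyl-5-{2-[(triethylsilyl)oxy]propan-2-yl}-1,2,3,3a,4,5,6,7-octahydroazulen-6-yl (2E)-3-[4-(acetyloxy)-3-methoxyphenyl]prop-2-enoate
Product: 17 (3S,3aS,5S,6S)-5-(2-hydroxypropan-2-yl)-3,8-dimethyl-1,2,3,3a,4,5,6,7-octahydroazulen-6-yl (2E)-3-(4-hydroxy-3-methoxyphenyl)prop-2-enoate
Conditions: Bu4NF·3H2O, THF, 0 °C to rt; aq. NH4Cl
Reagents that add atoms: none
Why: Fluoride desilylation frees the tertiary alcohol and the basic medium cleaves the aryl acetate, which is far more labile than the alkyl cinnamate; acid is avoided because it would cyclise the tertiary alcohol onto C10.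

**Compound list**
1 | 2-methylbut-3-yn-2-ol | CC(C)(O)C#C | starting material
2 | ethylene | C=C | starting material
3 | 2-methyl-3-methylidenepent-4-en-2-ol | CC(C)(O)C(=C)C=C | intermediate
4 | triethyl[(2-methyl-3-methylidenepent-4-en-2-yl)oxy]silane | CC[Si](CC)(CC)OC(C)(C)C(=C)C=C | intermediate
5 | 3-methylcyclohex-2-en-1-one | CC1=CC(=O)CCC1 | starting material
6 | 2-methylcyclohex-2-ene-1,4-dione | CC1=CC(=O)CCC1=O | intermediate
7 | rac-(4aR,8aS)-8a-methyl-6-{2-[(triethylsilyl)oxy]propan-2-yl}-4a,5,8,8a-tetrahydronaphthalene-1,4(2H,3H)-dione (cis-fused) | C[C@]12CC=C(C(C)(C)O[Si](CC)(CC)CC)C[C@H]1C(=O)CCC2=O | intermediate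
8 | rac-(4aS,8aS)-8a-methyl-4-methylidene-6-{2-[(triethylsilyl)oxy]propan-2-yl}-3,4,4a,5,8,8a-hexahydronaphthalen-1(2H)-one | C[C@]12CC=C(C(C)(C)O[Si](CC)(CC)CC)C[C@H]1C(=C)CCC2=O | intermediate
9 | rac-(4S,4aS,8aS)-4,8a-dimethyl-6-{2-[(triethylsilyl)oxy]propan-2-yl}-3,4,4a,5,8,8a-hexahydronaphthalen-1(2H)-one | C[C@]12CC=C(C(C)(C)O[Si](CC)(CC)CC)C[C@H]1[C@@H](C)CCC2=O | intermediate
10 | (1S,4S,4aS,8aS)-4,8a-dimethyl-6-{2-[(triethylsilyl)oxy]propan-2-yl}-1,2,3,4,4a,5,8,8a-octahydronaphthalen-1-ol | C[C@]12CC=C(C(C)(C)O[Si](CC)(CC)CC)C[C@H]1[C@@H](C)CC[C@@H]2O | intermediate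
11 | (1S,4S,4aS,8aS)-4,8a-dimethyl-6-{2-[(triethylsilyl)oxy]propan-2-yl}-1,2,3,4,4a,5,8,8a-octahydronaphthalen-1-yl methanesulfonate | C[C@]12CC=C(C(C)(C)O[Si](CC)(CC)CC)C[C@H]1[C@@H](C)CC[C@@H]2OS(C)(=O)=O | intermediate
12 | 7β-boranyl adduct of 11 (6β-H, 7β-BH2; other centres as in 11) | C[C@]12C[C@H](B)[C@@H](C(C)(C)O[Si](CC)(CC)CC)C[C@H]1[C@@H](C)CC[C@@H]2OS(C)(=O)=O | intermediate
13 | (1S,4S,4aS,6S,7S,8aS)-7-hydroxy-4,8a-dimethyl-6-{2-[(triethylsilyl)oxy]propan-2-yl}decahydronaphthalen-1-yl methanesulfonate | C[C@]12C[C@H](O)[C@@H](C(C)(C)O[Si](CC)(CC)CC)C[C@H]1[C@@H](C)CC[C@@H]2OS(C)(=O)=O | intermediate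
14 | (3S,3aS,5S,6S)-3,8-dimethyl-5-{2-[(triethylsilyl)oxy]propan-2-yl}-1,2,3,3a,4,5,6,7-octahydroazulen-6-ol | O[C@H]1CC(C)=C2CC[C@H](C)[C@@H]2C[C@@H]1C(C)(C)O[Si](CC)(CC)CC | intermediate
15 | (2E)-3-[4-(acetyloxy)-3-methoxyphenyl]prop-2-enoic acid | COc1cc(/C=C/C(=O)O)ccc1OC(C)=O | starting material
16 | (3S,3aS,5S,6S)-3,8-dimethyl-5-{2-[(triethylsilyl)oxy]propan-2-yl}-1,2,3,3a,4,5,6,7-octahydroazulen-6-yl (2E)-3-[4-(acetyloxy)-3-methoxyphenyl]prop-2-enoate | COc1cc(/C=C/C(=O)O[C@H]2CC(C)=C3CC[C@H](C)[C@@H]3C[C@@H]2C(C)(C)O[Si](CC)(CC)CC)ccc1OC(C)=O | intermediate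
17 | (3S,3aS,5S,6S)-5-(2-hydroxypropan-2-yl)-3,8-dimethyl-1,2,3,3a,4,5,6,7-octahydroazulen-6-yl (2E)-3-(4-hydroxy-3-methoxyphenyl)prop-2-enoate | COc1cc(/C=C/C(=O)O[C@H]2CC(C)=C3CC[C@H](C)[C@@H]3C[C@@H]2C(C)(C)O)ccc1O | target

**Count**
Total steps: 11. Longest linear sequence: 10 (steps 2–11; the diene branch, step 1 then steps 3–11, is also 10).

**Three steps most likely to fail**

Step 3 (Diels–Alder). The side-chain position rests on the uncatalysed regiochemistry, the ene-dione can tautomerise to methylhydroquinone, and the adduct is racemic. The fallback sets out from 6 and comes back at 7. Reduce 6 regio- and enantioselectively at the less hindered C4 carbonyl by transfer hydrogenation [RuCl(p-cymene)(TsDPEN), HCO2H/Et3N, ligand enantiomer chosen for the R alcohol] to (R)-4-hydroxy-2-methylcyclohex-2-en-1-one F1, and acetylate it to (1R)-3-methyl-4-oxocyclohex-2-en-1-yl acetate F2. The single remaining carbonyl now fixes the orientation and the acetate shields one face in a Me2AlCl-promoted cycloaddition with 4 (−40 °C, or high pressure without Lewis acid if the allylic silyl ether of 4 ionises), giving the acetoxy decalinone F3. Methanolysis (K2CO3, MeOH) gives the hydroxy decalinone F4, and Dess–Martin oxidation returns 7 as a single enantiomer, after which step 6 only has to set the carbinol centre.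

Step 6 (catalyst-controlled reduction and resolution). The substrate's own facial bias may override the catalyst in one enantiomer. The fallback sets out from 9 and comes back at 10. Reduce racemic 9 under thermodynamic control (Li, NH3, THF) to the racemic equatorial 1β-alcohol F5. Esterify with (S)-2-methoxy-2-phenylacetic acid (DCC, DMAP), separate the diastereomeric esters by crystallisation or chromatography to obtain the (S)-O-methylmandelate F6, and cleave it (KOH, MeOH) to 10.

Step 9 (1,2-shift). The mesylate may ionise sluggishly, the C10 cation may lose the wrong proton, or the silyl ether oxygen may trap it as a cyclic ether. The fallback sets out from 10 and comes back at 14. Oxidise 10 (Dess–Martin) to the single-enantiomer ketone F7 and convert it with NH2OH·HCl/NaOAc to the oxime F8. Reduce with Na in n-PrOH to the equatorial 1β-amine F9, then hydroborate and oxidise as in step 8 to the amino alcohol F10. Diazotise (NaNO2, aqueous AcOH, 0 °C): the diazonium ion departs at 0 °C with the same antiperiplanar C4a shift (Demjanov-type deaminative rearrangement) and gives 14 under conditions too mild for the competing pathways.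

**Further compounds**
F1 | step 3 | (R)-4-hydroxy-2-methylcyclohex-2-en-1-one | CC1=C[C@H](O)CCC1=O
F2 | step 3 | (1R)-3-methyl-4-oxocyclohex-2-en-1-yl acetate | CC1=C[C@H](OC(C)=O)CCC1=O
F3 | step 3 | cis-fused 4β-acetoxy-8a-methyl-6-{2-[(triethylsilyl)oxy]propan-2-yl}-3,4,4a,5,8,8a-hexahydronaphthalen-1(2H)-one (4aβ-H, 8aβ-CH3) | C[C@]12CC=C(C(C)(C)O[Si](CC)(CC)CC)C[C@H]1[C@H](OC(C)=O)CCC2=O
F4 | step 3 | cis-fused 4β-hydroxy-8a-methyl-6-{2-[(triethylsilyl)oxy]propan-2-yl}-3,4,4a,5,8,8a-hexahydronaphthalen-1(2H)-one | C[C@]12CC=C(C(C)(C)O[Si](CC)(CC)CC)C[C@H]1[C@H](O)CCC2=O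
F5 | step 6 | racemic form of alcohol 10 (1β-OH) | C[C@]12CC=C(C(C)(C)O[Si](CC)(CC)CC)C[C@H]1[C@@H](C)CC[C@@H]2O
F6 | step 6 | (S)-2-methoxy-2-phenylacetate of 10 | CO[C@H](C(=O)O[C@H]1CC[C@H](C)[C@@H]2CC(C(C)(C)O[Si](CC)(CC)CC)=CC[C@]12C)c1ccccc1
F7 | step 9 | (4S,4aS,8aS)-4,8a-dimethyl-6-{2-[(triethylsilyl)oxy]propan-2-yl}-3,4,4a,5,8,8a-hexahydronaphthalen-1(2H)-one, single enantiomer | C[C@]12CC=C(C(C)(C)O[Si](CC)(CC)CC)C[C@H]1[C@@H](C)CCC2=O
F8 | step 9 | oxime of F7 | C[C@]12CC=C(C(C)(C)O[Si](CC)(CC)CC)C[C@H]1[C@@H](C)CCC2=NO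
F9 | step 9 | 1β-amine corresponding to 10 (NH2 in place of OH) | C[C@]12CC=C(C(C)(C)O[Si](CC)(CC)CC)C[C@H]1[C@@H](C)CC[C@@H]2N
F10 | step 9 | 1β-amino-7β-hydroxy decalin corresponding to 13 (NH2 in place of the mesylate) | C[C@]12C[C@H](O)[C@@H](C(C)(C)O[Si](CC)(CC)CC)C[C@H]1[C@@H](C)CC[C@@H]2N
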